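**Plan**

1. Numbering used below: the cyclooctane carbons are C1–C8 (C1 = CH bearing 2-methylpropanoyl, C2 = ketone, C3 = C(O)(prenyl), C4 = bridging ketone, C5 = C(prenyl), C6 = CH2, C7 = CH(prenyl), C8 = C(CH3)(side chain)); C9 is the lactone carbonyl on C5.
2. Cuts, last to first: O–OH (from the tertiary allylic alcohol); the C1'–C2' bond of the C7 prenyl group (exocyclic C7=CH2, hydroboration/Suzuki); C5–C6 (ring closure); C1–C2 (aldol, then oxidation); C8–C7 (conjugate addition); C3–O and O–C9 (hydroxylation/lactonisation of a symmetric keto diester).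
3. Enabling feature: the five-membered lactone (O, C9, C5, C4, C3) is a tetronic acid in its furan-2,4-dione form, so C5 between C9=O and C4=O is an acidic, soft carbon nucleophile. C7 carries a one-carbon branch, so C6–C7–C1' can be a 2-substituted allyl unit whose second terminus later becomes the first carbon of the C7 prenyl group.
4. Ring order: the lactone ring is made first (step 2); the cyclooctane, and with it the 8-oxabicyclo[5.2.1]decane core, is closed in one palladium-catalysed allylic alkylation (step 12) of an open-chain precursor joined from aldehyde 6 and ketone 16.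
5. Stereochemistry: C3 by catalytic enantioselective hydroxylation and C8 by catalytic enantioselective conjugate addition; C5 is forced by C3 in the ring closure, C7 follows by substrate-controlled hydroboration of the bicycle, and the enolisable C1 settles thermodynamically.

Key step: step 12

Assumption: in steps 2 and 6 the enantiomer of the chiral ligand that gives the drawn configuration is used (both antipodes are accessible), and the configuration of the enolisable 1,3-diketone methine C1 in the target is taken to be the more stable one.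

**Route**

Step 1
Reactants: 1 dimethyl 3-oxopentanedioate; 2 1-bromo-3-methylbut-2-ene (two equivalents)
Product: 3 dimethyl 2,4-bis(3-methylbut-2-en-1-yl)-3-oxopentanedioate (diastereomer mixture; both centres enolisable)
Conditions: NaH (2 × 1.0 equiv), 2 (2 × 1.0 equiv), THF, 0 °C to rt
Reagents that add atoms: none
Why: Twofold enolate C-alkylation of the acetonedicarboxylate; after the first alkylation the remaining unsubstituted CH2 is the more acidic and less hindered site, so the 2,4-dialkyl product should form, and its two centres are lost or reset later.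

Step 2
Reactants: 3
Product: 5 methyl (2R)-3-hydroxy-2,4-bis(3-methylbut-2-en-1-yl)-5-oxo-2,5-dihydrofuran-2-carboxylate, via hydroxy diester 4 (not isolated)
Conditions: Ni(ClO4)2·6H2O (10 mol%), DBFOX-Ph (11 mol%), 2-(benzenesulfonyl)-3-phenyloxaziridine (1.0 equiv), 4 Å MS, CH2Cl2, rt; then Et3N, rt; 1 M HCl
Reagents that add atoms: 2-(benzenesulfonyl)-3-phenyloxaziridine, O=S(=O)(c1ccccc1)N1OC1c1ccccc1
Why: Catalytic enantioselective α-hydroxylation of a β-keto ester (the chiral Lewis acid chelates the 1,3-dicarbonyl unit and the oxaziridine transfers oxygen to one enolate face, which sets C3; by symmetry either α-carbon gives the same product), followed by base-induced lactonisation of the tertiary alcohol onto the distal ester, driven by formation of the acidic tetronic acid.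

Step 3
Reactants: 5
Product: 6 (2R)-3-hydroxy-2,4-bis(3-methylbut-2-en-1-yl)-5-oxo-2,5-dihydrofuran-2-carbaldehyde
Conditions: DIBAL-H (2.1 equiv), CH2Cl2, −78 °C; aq. Rochelle salt
Reagents that add atoms: none
Why: Partial reduction of an α-alkoxy, α-quaternary ester by DIBAL-H at low temperature (stable chelated aluminium hemiacetal); the first equivalent forms the aluminium tetronate, whose delocalised anion shields the lactone and enol carbonyls.

Step 4
Reactants: 7 pent-1-en-4-yne; 8 2-methylpropanal
Product: 10 (4E)-2,5-dimethylocta-4,7-dien-3-ol (racemic), via alkenylalane 9 (not isolated)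
Conditions: Me3Al (2 equiv), Cp2ZrCl2 (0.2 equiv), CH2Cl2, 0 °C to rt; then n-BuLi, hexane/THF, −78 °C; then 8, −78 °C to rt; 1 M HCl
Reagents that add atoms: trimethylaluminium, C[Al](C)C
Why: Zirconium-catalysed syn-carboalumination of the terminal alkyne gives the E-alkenylalane regio- and stereoselectively, and its alanate adds to the aldehyde; the carbinol centre is removed in step 5.

Step 5
Reactants: 10
Product: 11 (4E)-2,5-dimethylocta-4,7-dien-3-one
Conditions: Dess–Martin periodinane, CH2Cl2, 0 °C to rt
Reagents that add atoms: none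
Why: Dess–Martin oxidation of the allylic alcohol under non-basic conditions, which should keep the skipped diene out of conjugation and preserve the E geometry.

Step 6
Reactants: 11 (4E)-2,5-dimethylocta-4,7-dien-3-one; 12 tert-butyldimethyl(prop-2-yn-1-yloxy)silane
Product: 14 (5S)-5-{3-[(tert-butyldimethylsilyl)oxy]prop-1-en-2-yl}-2,5-dimethyloct-7-en-3-one, via alkenylaluminium 13 (not isolated)
Conditions: 12, DIBAL-H, Ni(dppp)Cl2 (3 mol%), THF, rt; then 11, CuCl2·2H2O (5 mol%), chiral sulfonate-bearing imidazolinium salt (carbene precursor, 5 mol%), THF, −30 °C; aq. Rochelle salt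
Reagents that add atoms: none
Why: Nickel-catalysed α-selective hydroalumination of the terminal alkyne, then copper–carbene-catalysed enantioselective conjugate addition of the 1,1-disubstituted alkenylaluminium to the acyclic β,β-disubstituted enone; this builds the quaternary centre C8 under catalyst control and brings in C7, C6 and the future first carbon of the C7 prenyl group.

Step 7
Reactants: 14; 15 2-methylbut-3-en-2-ol
Product: 16 (5S,7E)-5-{3-[(tert-butyldimethylsilyl)oxy]prop-1-en-2-yl}-9-hydroxy-2,5,9-trimethyldec-7-en-3-one
Conditions: second-generation Grubbs catalyst RuCl2(=CHPh)(PCy3)(H2IMes) (5 mol%), 15 (5 equiv), CH2Cl2, 40 °C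
Reagents that add atoms: none
Why: Olefin cross-metathesis of the monosubstituted allyl group with a tertiary allylic alcohol that does not homodimerise should give the E alkene; the hindered 1,1-disubstituted alkene on the quaternary carbon stays out.

Step 8
Reactants: 16; 6
Product: 17 (5S)-5-[(3S,5E)-3-{3-[(tert-butyldimethylsilyl)oxy]prop-1-en-2-yl}-1,7-dihydroxy-3,7-dimethyl-2-(2-methylpropanoyl)oct-5-en-1-yl]-4-hydroxy-3,5-bis(3-methylbut-2-en-1-yl)furan-2(5H)-one (epimer mixture at the carbinol carbon C2 and at C1)
Conditions: 16, LDA (2.2 equiv), THF, −78 °C; then 6 pre-treated with LiHMDS (1.0 equiv), THF, −78 °C; AcOH quench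
Reagents that add atoms: none
Why: Directed aldol addition: LDA deprotonates the ketone kinetically at the methylene and not at the isopropyl methine, and the lithium enolate adds to the non-enolisable aldehyde, whose tetronic acid is masked as its lithium salt; the two new centres need no control because one is oxidised next and the other is enolisable.

Step 9
Reactants: 17
Product: 18 (5R)-5-[(3S,5E)-3-{3-[(tert-butyldimethylsilyl)oxy]prop-1-en-2-yl}-7-hydroxy-3,7-dimethyl-2-(2-methylpropanoyl)oct-5-enoyl]-4-hydroxy-3,5-bis(3-methylbut-2-en-1-yl)furan-2(5H)-one (C1 epimers, interconverting)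
Conditions: Dess–Martin periodinane, CH2Cl2, 0 °C to rt
Reagents that add atoms: none
Why: Dess–Martin oxidation of the β-hydroxy ketone to the 1,3-diketone; the tertiary alcohol and the tetronic acid should be inert.

Step 10
Reactants: 18
Product: 19 (5R)-4-hydroxy-5-[(3S,5E)-7-hydroxy-3-(3-hydroxyprop-1-en-2-yl)-3,7-dimethyl-2-(2-methylpropanoyl)oct-5-enoyl]-3,5-bis(3-methylbut-2-en-1-yl)furan-2(5H)-one
Conditions: HF·pyridine, pyridine, THF, 0 °C to rt
Reagents that add atoms: none
Why: Buffered fluoride cleavage of the primary allylic silyl ether, which should leave the tertiary allylic alcohol and the acidic enols untouched.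

Step 11
Reactants: 19
Product: 20 methyl carbonate of the primary allylic alcohol of 19 (CH2OCO2CH3 on the propen-2-yl group)
Conditions: ClCO2Me, pyridine, CH2Cl2, 0 °C; then MeOH, rt
Reagents that add atoms: methyl chloroformate, COC(=O)Cl
Why: Carbonate formation by acylation of the primary allylic alcohol; the tertiary alcohol should not react, and any enol carbonate formed at the tetronic acid or the diketone is cleaved again by the methanol quench.

Step 12
Reactants: 20
Product: 21 (1R,4S,5R,7S)-4-[(2E)-4-hydroxy-4-methylpent-2-en-1-yl]-4-methyl-3-methylidene-1,7-bis(3-methylbut-2-en-1-yl)-5-(2-methylpropanoyl)-8-oxabicyclo[5.2.1]decane-6,9,10-trione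
Conditions: Pd2(dba)3 (5 mol%), PPh3 (20 mol%), THF, slow addition of 20 to 0.003 M, 60 °C
Reagents that add atoms: none
Why: Zerovalent palladium ionises the allylic methyl carbonate to a 2-substituted π-allylpalladium cation, the methoxide set free with CO2 deprotonates the tetronic acid, and the tetronate carbon C5 attacks an allyl terminus (C6) on the face opposite to palladium. The closest known reaction type is the intramolecular Tsuji–Trost allylic alkylation of 1,3-dicarbonyl compounds, which is known to close medium rings and to C-allylate 3-substituted tetronic acids to quaternary furan-2,4-diones. The cyclooctane (C1–C8) is closed by attack at the terminus of an allyl unit tethered through its central carbon C7, so the new C7=CH2 bond lies outside the ring (exo mode); the same bond completes the nine-membered ring through the lactone and hence the 8-oxabicyclo[5.2.1]decane core. The new quaternary centre C5 is controlled by C3, because the five-atom tether C2–C1–C8–C7–C6 can reach C5 only on the face of the planar tetronate that carries C2, so the two prenyl groups end up cis on the lactone; the enolisable centre C1 should settle under the weakly basic conditions with the 2-methylpropanoyl group trans to the larger C8 substituent. The step needs C- over O-allylation (O-allyl enol ethers re-ionise with palladium or pass by [3,3] shift to the same product), cyclisation over oligomerisation (high dilution) and ionisation of the carbonate only (the tertiary allylic alcohol is not activated); β-hydride elimination is impossible because C8 is quaternary, and both allyl termini are CH2 groups, so either gives the same product.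

Step 13
Reactants: 21; 22 1-bromo-2-methylprop-1-ene
Product: 24 (1R,3S,4R,5R,7S)-4-[(2E)-4-hydroxy-4-methylpent-2-en-1-yl]-4-methyl-1,3,7-tris(3-methylbut-2-en-1-yl)-5-(2-methylpropanoyl)-8-oxabicyclo[5.2.1]decane-6,9,10-trione, via alkylborane 23 (not isolated)
Conditions: 9-BBN (3.5 equiv), THF, 0 °C to rt; then 22, Pd(dppf)Cl2 (10 mol%), AsPh3 (10 mol%), K3PO4 (3 M aq.), DMF, rt
Reagents that add atoms: none
Why: Anti-Markovnikov hydroboration of the 1,1-disubstituted alkene with 9-BBN (faster than at the trisubstituted alkenes, the hindered E alkene and the hindered ketones) and B-alkyl Suzuki–Miyaura coupling complete the prenyl group; C7 is set by substrate control, the borane adding to the alkene face away from the C8 methyl group and the lactone bridge (O–C9), so that hydrogen arrives trans and the new CH2 cis to them.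

Step 14
Reactants: 24
Product: 25 (1R,3S,4R,5R,7S)-4-[(2E)-4-hydroperoxy-4-methylpent-2-en-1-yl]-4-methyl-1,3,7-tris(3-methylbut-2-en-1-yl)-5-(2-methylpropanoyl)-8-oxabicyclo[5.2.1]decane-6,9,10-trione (CNP0545483.1)
Conditions: H2O2 (50% aq., 20 equiv), H2SO4 (0.1 equiv), THF, 0 °C
Reagents that add atoms: hydrogen peroxide, OO
Why: Acid-catalysed perhydrolysis of a tertiary allylic alcohol (SN1 exchange through the tertiary allylic cation, which excess hydrogen peroxide should capture at the more substituted terminus with the E alkene retained); the prenyl alkenes should not be protonated in this cold, dilute acid, and C1 stays at its thermodynamic configuration.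

**Compound list**

1 | dimethyl 3-oxopentanedioate | COC(=O)CC(=O)CC(=O)OC | starting material
2 | 1-bromo-3-methylbut-2-ene | CC(C)=CCBr | starting material
3 | dimethyl 2,4-bis(3-methylbut-2-en-1-yl)-3-oxopentanedioate | COC(=O)C(CC=C(C)C)C(=O)C(CC=C(C)C)C(=O)OC | intermediate
4 | dimethyl (2R)-2-hydroxy-2,4-bis(3-methylbut-2-en-1-yl)-3-oxopentanedioate (C4 epimers) | COC(=O)[C@@](O)(CC=C(C)C)C(=O)C(CC=C(C)C)C(=O)OC | intermediate
5 | methyl (2R)-3-hydroxy-2,4-bis(3-methylbut-2-en-1-yl)-5-oxo-2,5-dihydrofuran-2-carboxylate | COC(=O)[C@]1(CC=C(C)C)OC(=O)C(CC=C(C)C)=C1O | intermediate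
6 | (2R)-3-hydroxy-2,4-bis(3-methylbut-2-en-1-yl)-5-oxo-2,5-dihydrofuran-2-carbaldehyde | O=C[C@]1(CC=C(C)C)OC(=O)C(CC=C(C)C)=C1O | intermediate
7 | pent-1-en-4-yne | C=CCC#C | starting material
8 | 2-methylpropanal | CC(C)C=O | starting material
9 | dimethyl[(1E)-2-methylpenta-1,4-dien-1-yl]alumane | C[Al](C)/C=C(\C)CC=C | intermediate
10 | (4E)-2,5-dimethylocta-4,7-dien-3-ol (racemic) | CC(C)C(O)/C=C(\C)CC=C | intermediate
11 | (4E)-2,5-dimethylocta-4,7-dien-3-one | CC(C)C(=O)/C=C(\C)CC=C | intermediate
12 | tert-butyldimethyl(prop-2-yn-1-yloxy)silane | C#CCO[Si](C)(C)C(C)(C)C | starting material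
13 | {3-[(tert-butyldimethylsilyl)oxy]prop-1-en-2-yl}bis(2-methylpropyl)alumane | C=C(CO[Si](C)(C)C(C)(C)C)[Al](CC(C)C)CC(C)C | intermediate
14 | (5S)-5-{3-[(tert-butyldimethylsilyl)oxy]prop-1-en-2-yl}-2,5-dimethyloct-7-en-3-one | CC(C)C(=O)C[C@](C)(CC=C)C(=C)CO[Si](C)(C)C(C)(C)C | intermediate
15 | 2-methylbut-3-en-2-ol | C=CC(C)(C)O | starting material
16 | (5S,7E)-5-{3-[(tert-butyldimethylsilyl)oxy]prop-1-en-2-yl}-9-hydroxy-2,5,9-trimethyldec-7-en-3-one | CC(C)C(=O)C[C@](C)(C/C=C/C(C)(C)O)C(=C)CO[Si](C)(C)C(C)(C)C | intermediate
17 | aldol adduct of 16 and 6: furanone 6 with its formyl carbon turned into CH(OH) bonded to C1 of the ketone (epimers at C1 and C2) | CC(C)C(=O)C(C(O)[C@]1(CC=C(C)C)OC(=O)C(CC=C(C)C)=C1O)[C@](C)(C/C=C/C(C)(C)O)C(=C)CO[Si](C)(C)C(C)(C)C | intermediate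
18 | 1,3-diketone from 17 (C2 now a ketone; C1 epimers) | CC(C)C(=O)C(C(=O)[C@]1(CC=C(C)C)OC(=O)C(CC=C(C)C)=C1O)[C@](C)(C/C=C/C(C)(C)O)C(=C)CO[Si](C)(C)C(C)(C)C | intermediate
19 | primary allylic alcohol from 18 (silyl group removed; C1 epimers) | CC(C)C(=O)C(C(=O)[C@]1(CC=C(C)C)OC(=O)C(CC=C(C)C)=C1O)[C@](C)(C/C=C/C(C)(C)O)C(=C)CO | intermediate
20 | allylic methyl carbonate of 19 (C1 epimers) | CC(C)C(=O)C(C(=O)[C@]1(CC=C(C)C)OC(=O)C(CC=C(C)C)=C1O)[C@](C)(C/C=C/C(C)(C)O)C(=C)COC(=O)OC | intermediate
21 | (1R,4S,5R,7S)-4-[(2E)-4-hydroxy-4-methylpent-2-en-1-yl]-4-methyl-3-methylidene-1,7-bis(3-methylbut-2-en-1-yl)-5-(2-methylpropanoyl)-8-oxabicyclo[5.2.1]decane-6,9,10-trione | C=C1C[C@@]2(CC=C(C)C)C(=O)O[C@@](CC=C(C)C)(C(=O)[C@@H](C(=O)C(C)C)[C@]1(C)C/C=C/C(C)(C)O)C2=O | intermediate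
22 | 1-bromo-2-methylprop-1-ene | CC(C)=CBr | starting material
23 | alkylborane: 24 with CH2–B(9-borabicyclo[3.3.1]nonan-9-yl) on C7 in place of prenyl | C(B1C2CCCC1CCC2)[C@H]1C[C@@]2(CC=C(C)C)C(=O)O[C@@](CC=C(C)C)(C(=O)[C@@H](C(=O)C(C)C)[C@]1(C)C/C=C/C(C)(C)O)C2=O | intermediate
24 | (1R,3S,4R,5R,7S)-4-[(2E)-4-hydroxy-4-methylpent-2-en-1-yl]-4-methyl-1,3,7-tris(3-methylbut-2-en-1-yl)-5-(2-methylpropanoyl)-8-oxabicyclo[5.2.1]decane-6,9,10-trione | CC(C)=CC[C@H]1C[C@@]2(CC=C(C)C)C(=O)O[C@@](CC=C(C)C)(C(=O)[C@@H](C(=O)C(C)C)[C@]1(C)C/C=C/C(C)(C)O)C2=O | intermediate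
25 | (1R,3S,4R,5R,7S)-4-[(2E)-4-hydroperoxy-4-methylpent-2-en-1-yl]-4-methyl-1,3,7-tris(3-methylbut-2-en-1-yl)-5-(2-methylpropanoyl)-8-oxabicyclo[5.2.1]decane-6,9,10-trione | CC(C)=CC[C@H]1C[C@@]2(CC=C(C)C)C(=O)O[C@@](CC=C(C)C)(C(=O)[C@@H](C(=O)C(C)C)[C@]1(C)C/C=C/C(C)(C)OO)C2=O | target

**Step count and risks**

Total step count: 14. Longest linear sequence: 11 steps (steps 4 to 14).

Step 12. What may go wrong: intermolecular allylation leading to oligomers, or closure through oxygen (the diketone enol to a six-membered ether, the tetronate oxygen to an eight-membered enol ether) that does not funnel on to the C-allylated product. The fallback sets out from 19 and leaves out step 11. An intramolecular Mitsunobu etherification (PPh3, diisopropyl azodicarboxylate, THF, high dilution) would engage the most acidic site, the tetronic acid oxygen on C4, with the primary allylic alcohol and give the cyclic 4-O-allyl tetronate F1. Heating F1 in toluene at 110 °C should then bring about the [3,3] Claisen rearrangement known for 4-O-allyl tetronates, forming the C5–C6 bond inside the molecule and moving the double bond to the exocyclic position; the route is rejoined at 21.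

Step 13. What may go wrong: reduction of ketone carbonyls by the borane, cleavage of the non-enolisable β-keto lactone by the basic aqueous medium of the coupling, or addition to the wrong face of the alkene. The fallback sets out from 21 and uses a neutral, smaller metal hydride. Rhodium-catalysed hydroformylation (Rh(acac)(CO)2, tris(2,4-di-tert-butylphenyl) phosphite, CO/H2, toluene, 80 °C) of the 1,1-disubstituted alkene should give only the linear product, the aldehyde F2, in which C7 carries CH2CHO. A Wittig reaction of F2 with the ylide from isopropyltriphenylphosphonium iodide and n-BuLi (THF, −78 to 0 °C, excess ylide to allow for the acidic diketone) would complete the prenyl group and return to the route at 24.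

Step 2. What may go wrong: poor discrimination of the enolate faces in the oxygen transfer to this acyclic substrate, or a second hydroxylation at the other α-carbon. The fallback sets out from 3 and replaces catalysis by resolution. Dimethyldioxirane in acetone at 0 °C would hydroxylate the enol without stereocontrol to the racemic hydroxy diester F3, which triethylamine closes to the racemic tetronic acid F4. Because F4 is a strong acid, it can be resolved by crystallisation of its salt with 1-phenylethylamine, the 1-phenylethylammonium tetronate F5 (the amine is used as the enantiomer that makes the salt of 5 the less soluble one); acidification of F5 returns to the route at 5.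

**Further compounds**

F1 | step 12 | cyclic 4-O-allyl tetronate: 19 with the tetronic acid oxygen on C4 bonded to the allylic CH2 (eight-membered enol ether) | C=C1COC2=C(CC=C(C)C)C(=O)O[C@@]2(CC=C(C)C)C(=O)C(C(=O)C(C)C)[C@]1(C)C/C=C/C(C)(C)O
F2 | step 13 | aldehyde: 24 with CH2CHO on C7 in place of prenyl | O=CC[C@H]1C[C@@]2(CC=C(C)C)C(=O)O[C@@](CC=C(C)C)(C(=O)[C@@H](C(=O)C(C)C)[C@]1(C)C/C=C/C(C)(C)O)C2=O
F3 | step 2 | racemic dimethyl 2-hydroxy-2,4-bis(3-methylbut-2-en-1-yl)-3-oxopentanedioate | COC(=O)C(O)(CC=C(C)C)C(=O)C(CC=C(C)C)C(=O)OC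
F4 | step 2 | racemic methyl 3-hydroxy-2,4-bis(3-methylbut-2-en-1-yl)-5-oxo-2,5-dihydrofuran-2-carboxylate | COC(=O)C1(CC=C(C)C)OC(=O)C(CC=C(C)C)=C1O
F5 | step 2 | 1-phenylethylammonium salt of 5 (one amine enantiomer, its configuration not encoded in the SMILES) | CC([NH3+])c1ccccc1.COC(=O)[C@]1(CC=C(C)C)OC(=O)C(CC=C(C)C)=C1[O-]
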